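In a one-step world, where starting material and coupling partner make target and nothing else, target in each run would climb to the charge of the coupling partner, the limiting reagent, which is 0.400 M in the spring run. Your hunch was that the winter run, at 3.00 times the spring charge of both, repeats the spring yield of 42.6% on starting material. Here is what we have.

| flask | starting material | coupling partner | time |
|---|---|---|---|
| spring | 0.500 M | 0.400 M |  |
| autumn | 0.500 M | 0.200 M |  |
| summer | 1.00 M | 0.400 M |  |
| winter | 1.50 M | 1.20 M | 34 h |

| run | time / h | [target] / M |
|---|---|---|
| spring run | 4.9 | 0.095 |
| spring run | 9.7 | 0.140 |
| spring run | 15 | 0.179 |
| spring run | 19 | 0.192 |
| spring run | 24 | 0.202 |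
| spring run | 29 | 0.207 |
| spring run | 34 | 0.213 |
| autumn run | 4.9 | 0.052 |
| autumn run | 9.7 | 0.076 |
| autumn run | 15 | 0.095 |
| autumn run | 19 | 0.103 |
| autumn run | 24 | 0.106 |
| autumn run | 29 | 0.108 |
| autumn run | 34 | 0.114 |
| summer run | 4.9 | 0.155 |
| summer run | 9.7 | 0.215 |
| summer run | 15 | 0.246 |
| summer run | 19 | 0.264 |
| summer run | 24 | 0.267 |
| summer run | 29 | 0.266 |
| summer run | 34 | 0.271 |

(readings scatter by 0.003 M)

- the power of [coupling partner] that the first rate follows, about the charge of the spring run; measure it at two percent of starting material made into target
- the power of [starting material] that the first rate follows, about the charge of the spring run; measure it at two percent of starting material made into target (one fixed amount of target, the same in the runs compared)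
- target in the winter run at 34 h, as a share of the starting material charged

- Overall: starting material + coupling partner -> target.
- Constant volume, constant temperature.
- The analysis sees a species whether free or bound.
- "The second partner" is coupling partner.
- An order is taken over about fifteen percent of the charge, up and down.

The readings level off short of that end, so we carry one number, which in the spring run is 0.532: the partner share, target at the last reading over coupling partner charged. The autumn run, with half the partner, gives 0.570, so we let the share ignore the partner charge, while the summer run, with twice the starting material, gives 0.677.

Logarithms turn this into a power. Taking mean starting material as the charge less half the target, 0.394 M in spring and 0.865 M in summer, the share climbs 0.105 decades over 0.342 decades, a power of 0.306. With the summer share as a first guess, the winter mean is 1.09 M, which is 0.442 decades above spring, so the winter share should be 0.728, and target 58.2% of the starting material charged, not your 42.6%.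

The same log ratio on the first readings gives 0.869 for the partner and 0.706 for starting material, but the spring run has by then turned 19.0% of its starting material, so we commit to about 1 for the partner and to between 0.706 and 1 for starting material.

The forecast, noting that the runs “all stall before the limiting partner is used up”, gives 1 for the partner, 0.9 for starting material and 54% for the winter run, a winter figure lower than our own.

The flask gives 1.0 for the partner, 0.83 for starting material and 56.9% for the winter run.

    starting material ⇌ intermediate, settled at all times (0.3670)
    intermediate + coupling partner → target (0.7092 M⁻¹ h⁻¹)
    coupling partner → lost reagent (0.04860 h⁻¹)
    2 starting material ⇌ idle substrate dimer, settled at all times (0.8390 M⁻¹)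

In the winter run that yield is a partner share of 0.712, higher than the spring 0.532. The coupling partner also decays by itself to lost reagent, and the same winter run without that loss gives 75.1% in place of 56.9%, a partner share of 0.939.

Readings and results come from a simulation from invented constants; scatter was added.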